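Remark on the chemistry: ring A is the anisole ring (C1 bridging oxygen, C2 OMe, C4 and C6 Br) and ring B the phenol ring (C1' bridging oxygen, C2' OH, C4' and C6' Br). The target has no stereocentre, and rotation about both aryl–oxygen bonds is assumed to be fast at room temperature, so no stereochemical element has to be set.

## The problem

The target 16 consists of two benzene rings joined through a single oxygen. Both carbons on that oxygen are flanked on each side (C2/C6 and C2'/C6'), so the ether is fourfold ortho-substituted and a copper-mediated or SNAr union of two finished halves meets severe hindrance. The two rings carry the same bromine pattern and differ only in OMe against OH, so the two oxygen substituents must be told apart by a protecting group that can be removed beside a methyl ether. The bromines stand ortho and para to the bridging oxygen but meta to OMe and OH. Bromination of the assembled ether would follow the stronger donors to C3, C5, C3' and C5', so every bromine has to arrive with a building block or by a non-electrophilic path. There are no stereocentres and nothing that relays stereochemistry. Four aryl bromides rule out hydrogenolysis, late palladium or nickel chemistry and alkyllithium reagents above low temperature, and the ring B hydroxyl must be masked during organometallic steps. The enabling feature lies on ring A: C1 (bridging oxygen) and C6 (bromine) are neighbours, and the oxygen on C2 can be derived from boron. C1 and C6 can therefore be the two carbons of an aryne whose boryl neighbour at C2 sends an oxygen nucleophile to C1 and leaves a carbanion at C6 for bromination.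

## Retrosynthesis

**16 from 15 (O–isopropyl bond).** The ring B hydroxyl is carried as an isopropyl ether, and the last step cleaves it in 15. A secondary alkyl aryl ether is cleaved by a boron trihalide much faster than a methyl ether, so the methoxy group of ring A should survive. A benzyl ether would also work, but hydrogenolysis is closed by the aryl bromides. The isopropyl ether is inert to Grignard reagents and to N-bromosuccinimide, and its phenol 7 is a stock compound.

**15 from 14 from 13 (O–CH3 bond, then C2–O bond).** The methoxy group is traced to phenol 14 and this to the pinacol boronate 13. The detour through boron is required by the key step. A methoxy group at C2 would steer a nucleophile to the distal aryne carbon C6, whereas a boryl group steers it to the proximal carbon C1. The boron is then converted to oxygen by oxidation. Both operations are routine and leave the four bromines alone.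

**13 from 6 and 8 (C1–O and C6–Br bonds).** Cutting both bonds on ring A gives the aryne 11, released from the iodoaryl triflate 6, and the phenol 8, used as its magnesium salt 9. The adduct 12 is brominated at C6 in the same flask.
- Against a direct coupling of two complete halves, this cut makes the hindered C–O bond by addition to a strained, highly electrophilic aryne, where flanking groups matter least. It also installs the C6 bromine, which would hinder any later C–O coupling, after that bond is made.
- The mirror assignment is the closest neighbour: ring B as the aryne, with the methyl ether already on the phenoxide partner. It would end two steps earlier, because oxidation of boron would then give 16 directly.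
- Ring A is kept as the aryne because the ortho-oxygen substituent of the nucleophile is then a protecting group. It can still be changed to a smaller or a chelating group if the untested addition step demands it. The price is the two extra steps.
- The forward reaction must deliver O-addition at C1, not C6, keep the arylmagnesium 12 alive until the bromine donor arrives, and leave the boronate and three C–Br bonds intact.

**6 from 5 from 2 from 1 (S–O bond, C–B bond, two C–I bonds).** The triflate 6 comes from phenol 5, which comes from the symmetrical diiodophenol 2 by exchange of one of two equivalent iodines for magnesium and borylation. Compound 2 comes from 4-bromophenol 1 by twofold ortho-iodination. Boron is introduced before the triflate on purpose. An ortho-magnesiated aryl triflate is the very species that collapses to an aryne, so the exchange is run on the phenoxide 3, where the C-magnesiated species 4 has no leaving group beside it.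

**8 from 7 (C4'–Br and C6'–Br bonds).** Ring B is obtained by dibromination of 2-isopropoxyphenol 7 para and ortho to the free hydroxyl. These are exactly the positions that end up para and ortho to the bridging oxygen.

## Roads not taken

**Alternative 1:** All four C–Br bonds are cut at once. In the forward direction the diamine A1, a diaryl ether with an amino group at C5 and at C5', would take up four bromines from N-bromosuccinimide ortho to the two amino groups to give A2. Twofold diazotisation and reduction would remove both nitrogens and lead to 15, and the final ether cleavage is shared with the chosen plan.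
- Merits: the ether bond is made before any ortho-bromine exists, so it is far less hindered. Every reaction type is textbook chemistry. Each amino group sits ortho to both positions that must be brominated and overrides the alkoxy and aryloxy donors.
- Weak points: both rings of A1 are para-alkoxyanilines, which N-bromosuccinimide can oxidise to quinone imines. C3 and C3' stay open for a fifth bromine. The nitro precursors of the amino groups are meta to the ether oxygen and cannot activate an SNAr, so the ether still needs a copper-mediated coupling. Two nitrogen atoms are carried in and out (two nitro reductions, a double diazotisation of weakly basic, di-ortho-brominated anilines).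
- Comparison: on precedent this road is better, and in step count it is probably equal or slightly shorter. The chosen plan has a convergent assembly, no oxidation-prone dianiline, and bromine positions fixed by construction instead of by stopping a fourfold substitution at the right point.

**Alternative 2:** Ring A is cut at C1–C6 and C2–C3. The silyl ketene acetal A3, made from the aryloxyacetate of 8, would add to 4,6-dibromo-2-pyrone A4 in a [4+2] cycloaddition. Loss of CO2 and methanol and desilylation would give the phenol A5, which is identical in structure with 14.
- Merits: no hindered aryl–oxygen bond has to be formed, because the C1–O bond starts as a simple O-alkylation of 8. Both ring A bromines arrive with the pyrone. The road joins the chosen route two steps before the target and could be shorter on paper.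
- Weak points: A4 is not a stock compound, and as a 6-bromopyrone it is a vinylogous acyl bromide. The nucleophilic carbon of A3 can therefore substitute bromide at C6 instead of closing the ring. A3 is a trisubstituted ketene acetal carrying a bulky aryloxy group and should be a sluggish dienophile. The regiochemistry rests on polarity matching alone.
- Comparison: this road has an untested key step and in addition an unknown building block. The chosen plan has one untested step, but both of its partners are made from commercial phenols by standard reactions.

**Alternative 3:** Ring B is cut at C1'–C6' and C2'–C3'. The aryloxyalkynylboronate A6, carrying ring A, would add to 3,5-dibromo-2-pyrone A7. Loss of CO2 would give the arylboronate A8, with the methoxy group already in place and boron where the hydroxyl belongs.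
- Merits: A7 is a well-behaved ambiphilic diene, and cycloadditions of alkynylboronates with 2-pyrones to arylboronates are known. One oxidation of A8 gives 16, so the end game is two steps shorter than in the chosen plan. This is a real advantage.
- Weak points: A6 is an aryl ynol ether. Its usual preparation from a halovinyl ether needs alkyllithium, which would attack the two aryl bromides of ring A. Ynol ethers are heat-sensitive, while pyrone cycloadditions of alkynylboronates need prolonged heating well above 100 °C. The boron-bearing carbon must also bond to C6 of the pyrone.
- Comparison: if A6 could be made and survived the heating, this road would be shorter overall. The chosen plan has bench-stable partners and a key step run at −78 °C, but a longer end game.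

Key step: step 5

## Route

Step 1
Reactants: 1 4-bromophenol
Product: 2 4-bromo-2,6-diiodophenol
Conditions: I2 (1.5 equiv), 30% aq. H2O2 (3 equiv), H2O, 50 °C; aq. Na2S2O3 work-up
Reagents that add atoms: iodine, II
Why: Electrophilic aromatic iodination; the para position is blocked by bromine, so iodine enters both positions ortho to the hydroxyl, and H2O2 reoxidises the iodide so that water is the only co-product.

Step 2
Reactants: 2 4-bromo-2,6-diiodophenol
Product: 5 4-bromo-2-iodo-6-(4,4,5,5-tetramethyl-1,3,2-dioxaborolan-2-yl)phenol, via chloromagnesium phenoxide 3 (not isolated), via dimagnesiated phenoxide 4 (not isolated)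
Conditions: MeMgCl (1.0 equiv), LiCl (1.0 equiv), THF, −30 °C; iPrMgCl (1.1 equiv), −30 to 0 °C; iPrOBpin (1.5 equiv), −30 °C to rt; aq. NH4Cl
Reagents that add atoms: 2-isopropoxy-4,4,5,5-tetramethyl-1,3,2-dioxaborolane, CC(C)OB1OC(C)(C)C(C)(C)O1
Why: Iodine–magnesium exchange on an unprotected iodophenol after deprotonation in the presence of LiCl is an established protocol; iodine exchanges far faster than bromine, the C,O-dimagnesiated species 4 resists a second exchange, and the arylmagnesium is borylated by the isopropoxyboronate. Running the exchange on the phenoxide avoids an ortho-magnesiated aryl triflate, which would eliminate to an aryne before it could be borylated.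

Step 3
Reactants: 5 4-bromo-2-iodo-6-(4,4,5,5-tetramethyl-1,3,2-dioxaborolan-2-yl)phenol
Product: 6 4-bromo-2-iodo-6-(4,4,5,5-tetramethyl-1,3,2-dioxaborolan-2-yl)phenyl trifluoromethanesulfonate
Conditions: Tf2O (1.3 equiv), pyridine (2.5 equiv), CH2Cl2, 0 °C to rt
Reagents that add atoms: trifluoromethanesulfonic anhydride, O=S(=O)(OS(=O)(=O)C(F)(F)F)C(F)(F)F
Why: O-sulfonylation of a phenol; the small, very reactive anhydride triflates even a di-ortho-substituted phenol, and ortho-boryl ortho-iodo aryl triflates are stable, isolable aryne precursors.

Step 4
Reactants: 7 2-isopropoxyphenol
Product: 8 2,4-dibromo-6-isopropoxyphenol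
Conditions: NBS (2.05 equiv), MeCN, 0 °C to rt
Reagents that add atoms: N-bromosuccinimide, O=C1CCC(=O)N1Br
Why: Electrophilic aromatic bromination; the free hydroxyl is the stronger donor, so bromine enters para and then ortho to it, as in the dibromination of guaiacol, and the neutral conditions spare the isopropyl ether.

Step 5
Reactants: 6 4-bromo-2-iodo-6-(4,4,5,5-tetramethyl-1,3,2-dioxaborolan-2-yl)phenyl trifluoromethanesulfonate; 8 2,4-dibromo-6-isopropoxyphenol
Product: 13 2-[3,5-dibromo-2-(2,4-dibromo-6-isopropoxyphenoxy)phenyl]-4,4,5,5-tetramethyl-1,3,2-dioxaborolane, via chloromagnesium aryloxide 9 (not isolated), via magnesiated triflate 10 (not isolated), via borylaryne 11 (not isolated), via arylmagnesium adduct 12 (not isolated)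
Conditions: 8 (2.5 equiv), iPrMgCl·LiCl (2.5 equiv), THF, −78 to 0 °C; then −78 °C, 6 (1.0 equiv), slow addition of iPrMgCl·LiCl (1.1 equiv), −78 to −40 °C; BrCl2C–CCl2Br (3 equiv), −78 °C to rt; aq. NH4Cl
Reagents that add atoms: 1,2-dibromo-1,1,2,2-tetrachloroethane, ClC(Cl)(Br)C(Cl)(Cl)Br
Why: Proposed new method: iodine–magnesium exchange at the C–I bond of 6 (faster at −78 °C than exchange at any C–Br bond or attack on the pinacol boronate) gives the magnesiated triflate 10, which loses Mg(OTf)Cl to form the 3-boryl-5-bromoaryne 11; the aryloxide 9, present in excess, adds through oxygen to the aryne carbon next to boron (C1), and the arylmagnesium 12 left at C6 is brominated by 1,2-dibromotetrachloroethane with loss of tetrachloroethene. The closest known reaction types are the ortho-selective addition of amines to 3-borylarynes generated in this way and the addition of magnesium thiolates, selenolates and amides to arynes followed by electrophilic trapping of the arylmagnesium; the use of a magnesium aryloxide as the nucleophile is the untested part. No ring is closed and no stereocentre is formed. The step needs attack at C1 and not C6: the electropositive boryl group disfavours carbanion character on the carbon next to it and can bind the aryloxide at its empty orbital before delivery, and the bromine at C4 works in the same direction because the carbanion at C6 is then meta and not para to it. It also needs O-arylation and not C-arylation, which is secured because both ortho positions and the para position of 9 are substituted. Slow addition of the exchange reagent to a mixture of 6 and excess 9 keeps isopropylmagnesium chloride and 10 from competing for the aryne, and the aprotic medium keeps 12 intact until the bromine donor is added.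

Step 6
Reactants: 13 2-[3,5-dibromo-2-(2,4-dibromo-6-isopropoxyphenoxy)phenyl]-4,4,5,5-tetramethyl-1,3,2-dioxaborolane
Product: 14 3,5-dibromo-2-(2,4-dibromo-6-isopropoxyphenoxy)phenol
Conditions: NaBO3·4H2O (3 equiv), THF/H2O (1:1), rt
Reagents that add atoms: sodium perborate (NaBO3, used as the tetrahydrate), [Na+].[O-]OB=O
Why: Oxidation of an arylboronate to a phenol by 1,2-shift of the aryl group from boron to oxygen in the peroxoborate; the mild, nearly neutral conditions leave aryl bromides and ethers untouched.

Step 7
Reactants: 14 3,5-dibromo-2-(2,4-dibromo-6-isopropoxyphenoxy)phenol
Product: 15 1,5-dibromo-2-(2,4-dibromo-6-methoxyphenoxy)-3-isopropoxybenzene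
Conditions: MeI (2 equiv), K2CO3 (2 equiv), DMF, rt to 40 °C
Reagents that add atoms: iodomethane, CI
Why: Williamson ether synthesis; the acidic bromophenol is fully ionised by K2CO3 in DMF and the phenoxide is methylated by SN2 attack on iodomethane.

Step 8
Reactants: 15 1,5-dibromo-2-(2,4-dibromo-6-methoxyphenoxy)-3-isopropoxybenzene
Product: 16 3,5-dibromo-2-(2,4-dibromo-6-methoxyphenoxy)phenol
Conditions: BCl3 (1 M in CH2Cl2, 2.5 equiv), CH2Cl2, −20 to 0 °C; then MeOH, H2O
Reagents that add atoms: none
Why: Lewis-acid cleavage of an isopropyl aryl ether; after coordination of BCl3 the secondary alkyl group leaves as 2-chloropropane much faster than a methyl group can, so the methyl ether and the diaryl ether remain, a selectivity that is well established for isopropyl against methyl aryl ethers.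

## Compound list

1 | 4-bromophenol | Oc1ccc(Br)cc1 | starting material
2 | 4-bromo-2,6-diiodophenol | Oc1c(I)cc(Br)cc1I | intermediate
3 | chloromagnesium 4-bromo-2,6-diiodophenoxide | Cl[Mg]Oc1c(I)cc(Br)cc1I | intermediate
4 | chloromagnesium 4-bromo-2-(chloromagnesio)-6-iodophenoxide | Cl[Mg]Oc1c(I)cc(Br)cc1[Mg]Cl | intermediate
5 | 4-bromo-2-iodo-6-(4,4,5,5-tetramethyl-1,3,2-dioxaborolan-2-yl)phenol | Oc1c(I)cc(Br)cc1B1OC(C)(C)C(C)(C)O1 | intermediate
6 | 4-bromo-2-iodo-6-(4,4,5,5-tetramethyl-1,3,2-dioxaborolan-2-yl)phenyl trifluoromethanesulfonate | O=S(=O)(Oc1c(I)cc(Br)cc1B1OC(C)(C)C(C)(C)O1)C(F)(F)F | intermediate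
7 | 2-isopropoxyphenol | CC(C)Oc1ccccc1O | starting material
8 | 2,4-dibromo-6-isopropoxyphenol | CC(C)Oc1cc(Br)cc(Br)c1O | intermediate
9 | chloromagnesium 2,4-dibromo-6-isopropoxyphenoxide | CC(C)Oc1cc(Br)cc(Br)c1O[Mg]Cl | intermediate
10 | 4-bromo-2-(chloromagnesio)-6-(4,4,5,5-tetramethyl-1,3,2-dioxaborolan-2-yl)phenyl trifluoromethanesulfonate | O=S(=O)(Oc1c([Mg]Cl)cc(Br)cc1B1OC(C)(C)C(C)(C)O1)C(F)(F)F | intermediate
11 | 2-(5-bromo-2,3-didehydrophenyl)-4,4,5,5-tetramethyl-1,3,2-dioxaborolane (3-boryl-5-bromoaryne) | BrC1=CC#CC(B2OC(C)(C)C(C)(C)O2)=C1 | intermediate
12 | [5-bromo-2-(2,4-dibromo-6-isopropoxyphenoxy)-3-(4,4,5,5-tetramethyl-1,3,2-dioxaborolan-2-yl)phenyl]magnesium chloride | CC(C)Oc1cc(Br)cc(Br)c1Oc1c([Mg]Cl)cc(Br)cc1B1OC(C)(C)C(C)(C)O1 | intermediate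
13 | 2-[3,5-dibromo-2-(2,4-dibromo-6-isopropoxyphenoxy)phenyl]-4,4,5,5-tetramethyl-1,3,2-dioxaborolane | CC(C)Oc1cc(Br)cc(Br)c1Oc1c(Br)cc(Br)cc1B1OC(C)(C)C(C)(C)O1 | intermediate
14 | 3,5-dibromo-2-(2,4-dibromo-6-isopropoxyphenoxy)phenol | CC(C)Oc1cc(Br)cc(Br)c1Oc1c(O)cc(Br)cc1Br | intermediate
15 | 1,5-dibromo-2-(2,4-dibromo-6-methoxyphenoxy)-3-isopropoxybenzene | COc1cc(Br)cc(Br)c1Oc1c(OC(C)C)cc(Br)cc1Br | intermediate
16 | 3,5-dibromo-2-(2,4-dibromo-6-methoxyphenoxy)phenol | COc1cc(Br)cc(Br)c1Oc1c(O)cc(Br)cc1Br | target

## Step count and risks

Total: 8 steps. Longest linear sequence: 7 steps (steps 1, 2, 3, 5, 6, 7 and 8, from 4-bromophenol).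

**Step 5 (key step).**
- What may go wrong: the magnesium aryloxide may be too weak a nucleophile in its aggregated form, so that the aryne is consumed by the exchange reagent or by the magnesiated triflate. The doubly ortho-substituted aryloxide may attack the distal aryne carbon for steric reasons, against the direction set by boron. The arylmagnesium may be protonated before it is brominated.
- Fallback (known chemistry): from 8, nucleophilic aromatic substitution on commercially listed 3,5-dibromo-2-fluorobenzaldehyde F1 (K2CO3, DMA, 100 °C) should give 3,5-dibromo-2-(2,4-dibromo-6-isopropoxyphenoxy)benzaldehyde F2. Baeyer–Villiger oxidation (mCPBA, CH2Cl2) to 3,5-dibromo-2-(2,4-dibromo-6-isopropoxyphenoxy)phenyl formate F3 and hydrolysis (KOH, MeOH/H2O) return to the route at 14, by-passing 13.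

**Step 2.**
- What may go wrong: the exchange on the phenoxide may be incomplete or may go on to the second iodine. The poorly soluble dimagnesiated species may be protonated on work-up without having been borylated.
- Fallback: from 2, the hydroxyl is masked (MOMCl, iPr2NEt, CH2Cl2) to give 5-bromo-1,3-diiodo-2-(methoxymethoxy)benzene F4. Exchange of one iodine (iPrMgCl·LiCl, THF, −40 °C) and borylation with the isopropoxyboronate give 2-[5-bromo-3-iodo-2-(methoxymethoxy)phenyl]-4,4,5,5-tetramethyl-1,3,2-dioxaborolane F5. HCl in methanol removes the acetal and returns to the route at 5.

**Step 8.**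
- What may go wrong: the methyl ether of ring A may be cleaved as well, because BCl3 can be held in a chelate between the methoxy oxygen and the neighbouring bridging oxygen.
- Fallback: from 15, both alkyl groups are removed with excess BBr3 (CH2Cl2, −78 °C to rt) to give the symmetrical diol 2,2'-oxybis(3,5-dibromophenol) F6. Its two hydroxyl groups are equivalent, so methylation with one equivalent of MeI (K2CO3, acetone) can give only one monomethyl ether. This is 16, which is separated from recovered F6 and from the doubly methylated by-product, and the route is rejoined at 16.

## Further compounds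

F1 | step 5 | 3,5-dibromo-2-fluorobenzaldehyde | O=Cc1cc(Br)cc(Br)c1F
F2 | step 5 | 3,5-dibromo-2-(2,4-dibromo-6-isopropoxyphenoxy)benzaldehyde | CC(C)Oc1cc(Br)cc(Br)c1Oc1c(Br)cc(Br)cc1C=O
F3 | step 5 | 3,5-dibromo-2-(2,4-dibromo-6-isopropoxyphenoxy)phenyl formate | CC(C)Oc1cc(Br)cc(Br)c1Oc1c(Br)cc(Br)cc1OC=O
F4 | step 2 | 5-bromo-1,3-diiodo-2-(methoxymethoxy)benzene | COCOc1c(I)cc(Br)cc1I
F5 | step 2 | 2-[5-bromo-3-iodo-2-(methoxymethoxy)phenyl]-4,4,5,5-tetramethyl-1,3,2-dioxaborolane | COCOc1c(I)cc(Br)cc1B1OC(C)(C)C(C)(C)O1
F6 | step 8 | 2,2'-oxybis(3,5-dibromophenol) | Oc1cc(Br)cc(Br)c1Oc1c(O)cc(Br)cc1Br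
A1 | alternative 1 | 3-(5-amino-2-methoxyphenoxy)-4-isopropoxyaniline | COc1ccc(N)cc1Oc1cc(N)ccc1OC(C)C
A2 | alternative 1 | 3-(3-amino-2,4-dibromo-6-methoxyphenoxy)-2,6-dibromo-4-isopropoxyaniline | COc1cc(Br)c(N)c(Br)c1Oc1c(OC(C)C)cc(Br)c(N)c1Br
A3 | alternative 2 | {[2-(2,4-dibromo-6-isopropoxyphenoxy)-1-methoxyethenyl]oxy}trimethylsilane (double-bond geometry not defined) | COC(O[Si](C)(C)C)=COc1c(Br)cc(Br)cc1OC(C)C
A4 | alternative 2 | 4,6-dibromo-2H-pyran-2-one | O=C1C=C(Br)C=C(Br)O1
A5 | alternative 2 | 3,5-dibromo-2-(2,4-dibromo-6-isopropoxyphenoxy)phenol | CC(C)Oc1cc(Br)cc(Br)c1Oc1c(O)cc(Br)cc1Br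
A6 | alternative 3 | 2-[(2,4-dibromo-6-methoxyphenoxy)ethynyl]-4,4,5,5-tetramethyl-1,3,2-dioxaborolane | COc1cc(Br)cc(Br)c1OC#CB1OC(C)(C)C(C)(C)O1
A7 | alternative 3 | 3,5-dibromo-2H-pyran-2-one | O=C1OC=C(Br)C=C1Br
A8 | alternative 3 | 2-[3,5-dibromo-2-(2,4-dibromo-6-methoxyphenoxy)phenyl]-4,4,5,5-tetramethyl-1,3,2-dioxaborolane | COc1cc(Br)cc(Br)c1Oc1c(Br)cc(Br)cc1B1OC(C)(C)C(C)(C)O1
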